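**Assumptions (one line):** the SMILES is natural (+)-discodermolide, numbered C1 (lactone C=O) to C24 (diene terminus); (S)-Roche ester, both 2-butenes, (R)-but-3-yn-2-ol and vinyl bromide (THF solution) are taken as commercial.

## Retrosynthetic overview

1. Discodermolide ⇐ C7 ketone (CBS reduction sets C7; acid removes the two TBS groups).
2. Key disconnection C6–C7: Ni-catalysed radical acyl cross-coupling of the primary C6 radical from a C1–C6 iodolactone with a fully elaborated C7–C24 (Z)-enoyl S-2-pyridyl thioester.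
3. C7–C24 ⇐ B-alkyl Suzuki coupling at C14–C15 (C15–C24 alkyl iodide + C7–C14 (Z)-vinyl iodide); carbamate installed on the only free OH afterwards.
4. All three fragments ⇐ one (S)-Roche-ester aldehyde: Brown (E)-crotylation gives a common syn,anti triad (C1–C6 and C8–C13); Brown (Z)-crotylation plus Marshall allenylzinc addition gives C15–C22.
5. Ring order: the only ring (δ-lactone) is closed early by oxidative lactonisation of an iodo-triol, before fragment union.

## Route

### Common intermediate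

**Step 1**
Reactants: 1, methyl (S)-3-hydroxy-2-methylpropanoate
Product: 2, methyl (S)-2-methyl-3-[(triethylsilyl)oxy]propanoate
Conditions: TESCl, imidazole, CH2Cl2, 0 °C → rt
Reagents that add atoms: TESCl, CC[Si](Cl)(CC)CC
Why: Standard silylation; a primary TES ether can later be cleaved or oxidised selectively beside secondary TBS ethers.

**Step 2**
Reactants: 2
Product: 3, (S)-2-methyl-3-[(triethylsilyl)oxy]propanal
Conditions: DIBAL-H (1.1 equiv), CH2Cl2, −78 °C; Rochelle salt; used crude
Reagents that add atoms: none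
Why: Low-temperature DIBAL partial reduction stops at the aluminium hemiacetal, and the α-stereocentre survives if the aldehyde is not stored.

**Step 3**
Reactants: 3; 4, (E)-but-2-ene
Product: 5, (2S,3S,4S)-2,4-dimethyl-1-[(triethylsilyl)oxy]hex-5-en-3-ol
Conditions: 4, KOt-Bu, n-BuLi, THF, −78 → −45 °C; (−)-Ipc2BOMe; BF3·OEt2; 3, −78 °C; NaBO3·4H2O
Reagents that add atoms: none
Why: Brown crotylboration through a chair transition state: the E-crotyl unit gives the 3,4-anti relationship, and the (−)-Ipc2B reagent (from (+)-α-pinene) attacks the Si face, which is the Felkin (matched) sense and gives 2,3-syn.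

### C1–C6 iodolactone

**Step 4**
Reactants: 5
Product: 6, (2S,3R,4R)-2-methyl-4-[(2R)-oxiran-2-yl]-1-[(triethylsilyl)oxy]pentan-3-ol
Conditions: VO(acac)2 (5 mol %), t-BuOOH, CH2Cl2, 0 °C → rt
Reagents that add atoms: t-BuOOH, CC(C)(C)OO
Why: Hydroxyl-directed vanadium epoxidation of the homoallylic alcohol through a chair vanadate transition state with the C2 chain, C4-Me and C6 all equatorial sets C5 (3,5-syn, 4,5-anti); the minor epimer is removed by chromatography.

**Step 5**
Reactants: 6
Product: 7, (2S,3R,4R,5R)-6-iodo-2,4-dimethylhexane-1,3,5-triol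
Conditions: LiI, AcOH, THF, rt; then H2O added (AcOH/THF/H2O), rt
Reagents that add atoms: LiI, [Li+].[I-]
Why: Acid-assisted SN2 opening by iodide at the terminal epoxide carbon leaves C5 untouched, and the aqueous acetic acid then hydrolyses the primary TES ether in the same pot.

**Step 6**
Reactants: 7
Product: 8, (3R,4S,5R,6R)-4-hydroxy-6-(iodomethyl)-3,5-dimethyloxan-2-one (C1–C6 iodolactone)
Conditions: TEMPO (20 mol %), PhI(OAc)2 (3 equiv), CH2Cl2, rt
Reagents that add atoms: none
Why: TEMPO/BAIB oxidises only the primary alcohol; the aldehyde is trapped by the C5-OH as a six-membered lactol, which is oxidised to the δ-lactone (ring formation) without touching C3-OH or the stereocentres.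

### C7–C14 vinyl iodide

**Step 7**
Reactants: 5
Product: 9, 3-O-TBS ether of 5
Conditions: TBSOTf, 2,6-lutidine, CH2Cl2, −78 °C
Reagents that add atoms: TBSOTf, CC(C)(C)[Si](C)(C)OS(=O)(=O)C(F)(F)F
Why: Silylation of the hindered secondary alcohol (the future C11-OTBS).

**Step 8**
Reactants: 9
Product: 10, (2R,3R,4S)-3-[(tert-butyldimethylsilyl)oxy]-2,4-dimethyl-5-[(triethylsilyl)oxy]pentanal
Conditions: O3, CH2Cl2, −78 °C; then PPh3
Reagents that add atoms: ozone, O=[O+][O-]
Why: Ozonolysis of the only alkene gives the C9 aldehyde; reductive work-up avoids epimerising C10.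

**Step 9**
Reactants: 10
Product: 11, methyl (2Z,4S,5S,6S)-5-[(tert-butyldimethylsilyl)oxy]-4,6-dimethyl-7-[(triethylsilyl)oxy]hept-2-enoate
Conditions: (CF3CH2O)2P(O)CH2CO2Me, KHMDS, 18-crown-6, THF, −78 °C
Reagents that add atoms: Still–Gennari phosphonate, COC(=O)CP(=O)(OCC(F)(F)F)OCC(F)(F)F
Why: Still–Gennari olefination gives the C8=C9 (Z)-enoate under kinetic control with no epimerisation at C10.

**Step 10**
Reactants: 11
Product: 12, methyl (2Z,4S,5S,6R)-5-[(tert-butyldimethylsilyl)oxy]-4,6-dimethyl-7-oxohept-2-enoate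
Conditions: (COCl)2, DMSO, CH2Cl2, −78 → −30 °C; then i-Pr2NEt, → 0 °C
Reagents that add atoms: none
Why: Swern conditions cleave and oxidise a primary TES ether directly to the aldehyde while the secondary TBS ether is inert (oxidative desilylation).

**Step 11**
Reactants: 12
Product: 13, methyl (2Z,4S,5S,6S,7Z)-5-[(tert-butyldimethylsilyl)oxy]-8-iodo-4,6-dimethylnona-2,7-dienoate
Conditions: EtPPh3I, n-BuLi, THF; I2, −78 °C; NaHMDS, −20 °C; then 12, −78 → −20 °C
Reagents that add atoms: ethyltriphenylphosphonium iodide, CC[P+](c1ccccc1)(c1ccccc1)c1ccccc1.[I-]; iodine, II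
Why: Stork–Zhao–Wittig olefination with the α-iodo ylide gives the (Z)-2-iodoalkene (C13=C14) under kinetic control, as precedented on the same C11–C13 motif; the aldehyde reacts far faster than the hindered enoate.

### C15–C24 alkyl iodide

**Step 12**
Reactants: 3; 14, (Z)-but-2-ene
Product: 15, (2S,3S,4R)-2,4-dimethyl-1-[(triethylsilyl)oxy]hex-5-en-3-ol
Conditions: 14, KOt-Bu, n-BuLi, THF, −78 → −45 °C; (−)-Ipc2BOMe; BF3·OEt2; 3, −78 °C; NaBO3·4H2O
Reagents that add atoms: none
Why: Brown crotylboration with the Z-crotyl unit gives the C17/C18 syn relationship, and the same Si-face reagent control as in step 3 gives C16/C17 syn (syn,syn triad).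

**Step 13**
Reactants: 15
Product: 16, 3-O-TBS ether of 15
Conditions: TBSOTf, 2,6-lutidine, CH2Cl2, −78 °C
Reagents that add atoms: TBSOTf, CC(C)(C)[Si](C)(C)OS(=O)(=O)C(F)(F)F
Why: Silylation (the future C17-OTBS).

**Step 14**
Reactants: 16
Product: 17, (2S,3R,4S)-3-[(tert-butyldimethylsilyl)oxy]-2,4-dimethyl-5-[(triethylsilyl)oxy]pentanal
Conditions: O3, CH2Cl2, −78 °C; then PPh3
Reagents that add atoms: ozone, O=[O+][O-]
Why: Ozonolysis gives the C19 aldehyde.

**Step 15**
Reactants: 18, (R)-but-3-yn-2-ol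
Product: 19, (R)-but-3-yn-2-yl methanesulfonate
Conditions: MsCl, Et3N, CH2Cl2, −78 → 0 °C
Reagents that add atoms: MsCl, CS(=O)(=O)Cl
Why: Mesylation with retention at carbon.

**Step 16**
Reactants: 17; 19
Product: 20, C15–C22 homopropargylic alcohol (15-OTES, 17-OTBS, 19-OH, 20-Me, C21≡C22-H; C16–C20 configured as in the target)
Conditions: Pd(OAc)2 (5 mol %), PPh3 (5 mol %), Et2Zn (3 equiv), THF, −78 → −20 °C
Reagents that add atoms: none
Why: Marshall allenylzinc addition: anti-SN2′ oxidative addition, Pd→Zn transmetalation and a cyclic SE2′ transition state give the anti C19/C20 adduct; the (R)-mesylate sets 20S and therefore 19S, which is the Felkin (matched) sense relative to C18.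

**Step 17**
Reactants: 20; 21, vinyl bromide
Product: 22, C15–C24 enyne (C21≡C22–C23=C24)
Conditions: 21 (1 M in THF, excess), Pd(PPh3)4 (5 mol %), CuI (10 mol %), i-Pr2NH, THF, rt
Reagents that add atoms: none
Why: Sonogashira coupling of the terminal alkyne; the free C19-OH and the silyl ethers are tolerated.

**Step 18**
Reactants: 22
Product: 23, C15–C24 (Z)-diene (15-OTES, 17-OTBS, 19-OH)
Conditions: Zn(Cu/Ag), MeOH/H2O, 40 °C
Reagents that add atoms: none
Why: Boland reduction semi-reduces only the conjugated alkyne, cis-selectively, to give the (21Z)-terminal diene without over-reduction.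

**Step 19**
Reactants: 23
Product: 24, C15–C24 diol (15-OH, 19-OH, 17-OTBS)
Conditions: PPTS (0.2 equiv), MeOH/CH2Cl2, 0 °C
Reagents that add atoms: none
Why: Mild acid methanolysis removes the primary TES ether and leaves the hindered secondary TBS ether and the diene intact.

**Step 20**
Reactants: 24
Product: 25, C15–C24 primary iodide (15-I, 17-OTBS, 19-OH)
Conditions: I2, PPh3, imidazole, CH2Cl2, 0 °C
Reagents that add atoms: iodine, II
Why: Garegg–Appel iodination is selective for the primary alcohol; the C19-OH, flanked by two methyl-bearing carbons, does not react, and iodide outcompetes intramolecular ether formation.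

### Fragment union and end-game

**Step 21**
Reactants: 25; 13
Product: 26, methyl ester of the C7–C24 (Z)-enoic acid (11,17-bis-OTBS, 19-OH)
Conditions: 25, MeLi (1.0 equiv) then t-BuLi (2.1 equiv), Et2O, −78 °C; B-OMe-9-BBN (2.5 equiv), THF, → rt; then 13, Pd(dppf)Cl2 (10 mol %), aq K3PO4, DMF, rt
Reagents that add atoms: none
Why: B-alkyl Suzuki–Miyaura coupling (Marshall protocol) forms C14–C15 with retention of the (Z)-vinyl iodide geometry; the C19-OH is masked as its lithium alkoxide before the iodine–lithium exchange.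

**Step 22**
Reactants: 26
Product: 27, 19-O-carbamate of 26
Conditions: Cl3CC(O)NCO, CH2Cl2, 0 °C; then neutral Al2O3, rt
Reagents that add atoms: trichloroacetyl isocyanate, O=C=NC(=O)C(Cl)(Cl)Cl
Why: Kočovský carbamoylation of the only free hydroxyl; the trichloroacetyl group is cleaved on alumina without touching the ester.

**Step 23**
Reactants: 27
Product: 28, C7–C24 (Z)-enoic acid (19-OCONH2, 11,17-bis-OTBS)
Conditions: Me3SnOH, 1,2-dichloroethane, 70 °C
Reagents that add atoms: Me3SnOH, C[Sn](C)(C)O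
Why: Neutral tin-hydroxide ester hydrolysis avoids Z→E isomerisation and leaves the carbamate and TBS ethers intact.

**Step 24**
Reactants: 28
Product: 29, S-(pyridin-2-yl) thioester of 28
Conditions: 2,2′-dipyridyl disulfide, PPh3, CH2Cl2, rt
Reagents that add atoms: 2,2′-dipyridyl disulfide, c1ccc(SSc2ccccn2)nc1
Why: Mukaiyama/Corey–Nicolaou redox thioesterification under neutral conditions gives the acyl electrophile for nickel.

**Step 25 (key step)**
Reactants: 29; 8 (2 equiv)
Product: 30, 7-oxo-11,17-bis-O-TBS-discodermolide (C7 ketone, lactone and carbamate in place)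
Conditions: NiCl2·glyme (10 mol %), 4,4′-di-tert-butyl-2,2′-bipyridine (10 mol %), Mn powder (3 equiv), DMA/THF, 0 °C → rt
Reagents that add atoms: none
Why: Proposed new method: Ni(0) inserts into the acyl–S bond of 29, Ni(I) abstracts iodine from 8 to give the primary C6 radical (β-acyloxy radicals do not fragment and C5 is untouched), and radical capture by acyl–Ni(II) followed by reductive elimination from Ni(III) forms the C6–C7 ketone with no new stereocentre; the closest known reaction is the Weix Ni-catalysed reductive cross-electrophile ketone synthesis from S-2-pyridyl thioesters and alkyl iodides, here extended to a (Z)-enoyl donor and a β-acyloxy iodide, where radical capture at Ni should outrun Giese addition to the hindered enoyl β-carbon or to the diene, and Mn is used to limit direct metal insertion and ring-opening of 8.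

**Step 26**
Reactants: 30
Product: 31, 11,17-bis-O-TBS-discodermolide
Conditions: (R)-Me-CBS oxazaborolidine (2 equiv), catecholborane (5 equiv), toluene/CH2Cl2, −78 °C
Reagents that add atoms: none
Why: Corey–Bakshi–Shibata 1,2-reduction with the alkenyl group as the large substituent; the (R)-catalyst gives the 7S allylic alcohol, and catecholborane at −78 °C spares the lactone, carbamate and alkenes.

**Step 27**
Reactants: 31
Product: 32, (+)-discodermolide
Conditions: 3 N aq HCl, MeOH/THF, 0 °C → rt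
Reagents that add atoms: none
Why: Acidic removal of the two secondary TBS ethers; these are the proven final-step conditions for discodermolide and are tolerated by the lactone, carbamate and dienes.

## Compound list

1 | methyl (S)-3-hydroxy-2-methylpropanoate ((S)-Roche ester) | COC(=O)[C@@H](C)CO | starting material
2 | methyl (S)-2-methyl-3-[(triethylsilyl)oxy]propanoate | COC(=O)[C@@H](C)CO[Si](CC)(CC)CC | intermediate
3 | (S)-2-methyl-3-[(triethylsilyl)oxy]propanal | O=C[C@@H](C)CO[Si](CC)(CC)CC | intermediate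
4 | (E)-but-2-ene | C/C=C/C | starting material
5 | (2S,3S,4S)-2,4-dimethyl-1-[(triethylsilyl)oxy]hex-5-en-3-ol | CC[Si](CC)(CC)OC[C@H](C)[C@@H](O)[C@@H](C)C=C | intermediate
6 | (2S,3R,4R)-2-methyl-4-[(2R)-oxiran-2-yl]-1-[(triethylsilyl)oxy]pentan-3-ol | CC[Si](CC)(CC)OC[C@H](C)[C@@H](O)[C@@H](C)[C@@H]1CO1 | intermediate
7 | (2S,3R,4R,5R)-6-iodo-2,4-dimethylhexane-1,3,5-triol | OC[C@H](C)[C@@H](O)[C@@H](C)[C@@H](O)CI | intermediate
8 | (3R,4S,5R,6R)-4-hydroxy-6-(iodomethyl)-3,5-dimethyloxan-2-one | IC[C@@H]1OC(=O)[C@H](C)[C@@H](O)[C@H]1C | intermediate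
9 | 3-O-TBS ether of 5 | CC[Si](CC)(CC)OC[C@H](C)[C@@H](O[Si](C)(C)C(C)(C)C)[C@@H](C)C=C | intermediate
10 | (2R,3R,4S)-3-[(tert-butyldimethylsilyl)oxy]-2,4-dimethyl-5-[(triethylsilyl)oxy]pentanal | CC[Si](CC)(CC)OC[C@H](C)[C@@H](O[Si](C)(C)C(C)(C)C)[C@@H](C)C=O | intermediate
11 | methyl (2Z,4S,5S,6S)-5-[(tert-butyldimethylsilyl)oxy]-4,6-dimethyl-7-[(triethylsilyl)oxy]hept-2-enoate | CC[Si](CC)(CC)OC[C@H](C)[C@@H](O[Si](C)(C)C(C)(C)C)[C@@H](C)/C=C\C(=O)OC | intermediate
12 | methyl (2Z,4S,5S,6R)-5-[(tert-butyldimethylsilyl)oxy]-4,6-dimethyl-7-oxohept-2-enoate | O=C[C@H](C)[C@@H](O[Si](C)(C)C(C)(C)C)[C@@H](C)/C=C\C(=O)OC | intermediate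
13 | methyl (2Z,4S,5S,6S,7Z)-5-[(tert-butyldimethylsilyl)oxy]-8-iodo-4,6-dimethylnona-2,7-dienoate | I/C(C)=C\[C@H](C)[C@@H](O[Si](C)(C)C(C)(C)C)[C@@H](C)/C=C\C(=O)OC | intermediate
14 | (Z)-but-2-ene | C/C=C\C | starting material
15 | (2S,3S,4R)-2,4-dimethyl-1-[(triethylsilyl)oxy]hex-5-en-3-ol | CC[Si](CC)(CC)OC[C@H](C)[C@@H](O)[C@H](C)C=C | intermediate
16 | 3-O-TBS ether of 15 | CC[Si](CC)(CC)OC[C@H](C)[C@@H](O[Si](C)(C)C(C)(C)C)[C@H](C)C=C | intermediate
17 | (2S,3R,4S)-3-[(tert-butyldimethylsilyl)oxy]-2,4-dimethyl-5-[(triethylsilyl)oxy]pentanal | CC[Si](CC)(CC)OC[C@H](C)[C@@H](O[Si](C)(C)C(C)(C)C)[C@H](C)C=O | intermediate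
18 | (R)-but-3-yn-2-ol | C#C[C@@H](C)O | starting material
19 | (R)-but-3-yn-2-yl methanesulfonate | C#C[C@@H](C)OS(C)(=O)=O | intermediate
20 | C15–C22 homopropargylic alcohol (15-OTES, 17-OTBS, 19-OH) | CC[Si](CC)(CC)OC[C@H](C)[C@@H](O[Si](C)(C)C(C)(C)C)[C@H](C)[C@@H](O)[C@@H](C)C#C | intermediate
21 | vinyl bromide | BrC=C | starting material
22 | C15–C24 enyne (15-OTES, 17-OTBS, 19-OH) | CC[Si](CC)(CC)OC[C@H](C)[C@@H](O[Si](C)(C)C(C)(C)C)[C@H](C)[C@@H](O)[C@@H](C)C#CC=C | intermediate
23 | C15–C24 (21Z)-diene (15-OTES, 17-OTBS, 19-OH) | CC[Si](CC)(CC)OC[C@H](C)[C@@H](O[Si](C)(C)C(C)(C)C)[C@H](C)[C@@H](O)[C@@H](C)/C=C\C=C | intermediate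
24 | C15–C24 diene diol (15-OH, 19-OH, 17-OTBS) | OC[C@H](C)[C@@H](O[Si](C)(C)C(C)(C)C)[C@H](C)[C@@H](O)[C@@H](C)/C=C\C=C | intermediate
25 | C15–C24 diene iodide (15-I, 17-OTBS, 19-OH) | IC[C@H](C)[C@@H](O[Si](C)(C)C(C)(C)C)[C@H](C)[C@@H](O)[C@@H](C)/C=C\C=C | intermediate
26 | methyl ester of the C7–C24 (Z)-enoic acid (11,17-bis-OTBS, 19-OH) | C=C/C=C\[C@H](C)[C@H](O)[C@@H](C)[C@H](O[Si](C)(C)C(C)(C)C)[C@@H](C)C/C(C)=C\[C@H](C)[C@@H](O[Si](C)(C)C(C)(C)C)[C@@H](C)/C=C\C(=O)OC | intermediate
27 | 19-O-carbamate of 26 | C=C/C=C\[C@H](C)[C@H](OC(N)=O)[C@@H](C)[C@H](O[Si](C)(C)C(C)(C)C)[C@@H](C)C/C(C)=C\[C@H](C)[C@@H](O[Si](C)(C)C(C)(C)C)[C@@H](C)/C=C\C(=O)OC | intermediate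
28 | C7–C24 (Z)-enoic acid (19-OCONH2, 11,17-bis-OTBS) | C=C/C=C\[C@H](C)[C@H](OC(N)=O)[C@@H](C)[C@H](O[Si](C)(C)C(C)(C)C)[C@@H](C)C/C(C)=C\[C@H](C)[C@@H](O[Si](C)(C)C(C)(C)C)[C@@H](C)/C=C\C(=O)O | intermediate
29 | S-(pyridin-2-yl) thioester of 28 | C=C/C=C\[C@H](C)[C@H](OC(N)=O)[C@@H](C)[C@H](O[Si](C)(C)C(C)(C)C)[C@@H](C)C/C(C)=C\[C@H](C)[C@@H](O[Si](C)(C)C(C)(C)C)[C@@H](C)/C=C\C(=O)Sc1ccccn1 | intermediate
30 | 7-oxo-11,17-bis-O-TBS-discodermolide | C=C/C=C\[C@H](C)[C@H](OC(N)=O)[C@@H](C)[C@H](O[Si](C)(C)C(C)(C)C)[C@@H](C)C/C(C)=C\[C@H](C)[C@@H](O[Si](C)(C)C(C)(C)C)[C@@H](C)/C=C\C(=O)C[C@@H]1OC(=O)[C@H](C)[C@@H](O)[C@H]1C | intermediate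
31 | 11,17-bis-O-TBS-discodermolide | C=C/C=C\[C@H](C)[C@H](OC(N)=O)[C@@H](C)[C@H](O[Si](C)(C)C(C)(C)C)[C@@H](C)C/C(C)=C\[C@H](C)[C@@H](O[Si](C)(C)C(C)(C)C)[C@@H](C)/C=C\[C@@H](O)C[C@@H]1OC(=O)[C@H](C)[C@@H](O)[C@H]1C | intermediate
32 | (+)-discodermolide | C=C/C=C\[C@H](C)[C@H](OC(N)=O)[C@@H](C)[C@H](O)[C@@H](C)C/C(C)=C\[C@H](C)[C@@H](O)[C@@H](C)/C=C\[C@@H](O)C[C@@H]1OC(=O)[C@H](C)[C@@H](O)[C@H]1C | target

## Step count and risks

**Total steps:** 27.
**Longest linear sequence:** 17 (steps 1, 2, 12, 13, 14, 16–27).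

**Three steps most likely to fail:**

1. **Step 25 (radical acyl cross-coupling).** Risks are Ni binding or radical addition at the terminal diene, Z→E isomerisation of the enoyl unit or the enone product, β-elimination of the β-acyloxy ketone 30, and reductive ring-opening of 8. Fallback: run the same C6–C7 radical acylation one stage earlier, between 8 and the S-2-pyridyl thioester of the diene-free, carbamate-free C7–C13 acid (from 11 by hydrolysis and thioesterification). After reduction and protection of C7-OH, elaborate C13 (Swern, Zhao–Wittig) and attach C15–C24 last by the Suzuki coupling.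

2. **Step 26 (C7 reduction).** Facial selectivity on a (Z)-enone with a branched α′-substituent is uncertain. Fallback: abandon reagent control; use a non-selective Luche reduction, separate the C7 epimers, and recycle 7-epi-31 by MnO2 re-oxidation to 30.

3. **Step 21 (Suzuki coupling with a free C19-OH).** The alkyllithium may be quenched by the hydroxyl, or the alkoxide may interfere with borate formation. Fallback: replace the organolithium/borane sequence with a Ni-catalysed reductive cross-electrophile coupling of iodide 25 with vinyl iodide 13 (NiBr2·glyme/dtbbpy, Mn, DMA), which tolerates free hydroxyl groups.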